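## Analysis of the target

The target is a linear quaterphenyl of four phloroglucinol rings, A–B–C–D, in which rings B and C are each joined to their neighbours through two carbons that stand meta to one another; all twelve oxygens are free hydroxyls, and ring C, which carries the only chlorine, has no hydrogen left. There is no stereocentre. Rings A and D are symmetrical about their biaryl bonds, so the only possible stereogenic element is the B3–C1 axis (four ortho hydroxyls, two unsymmetrical rings), for which no configuration is specified. The free dodecaphenol is very electron-rich and will oxidise in air and react with any electrophile, so the oxygens must stay masked until the last step, and the aryl chloride excludes reductive unmasking that cleaves C–Cl bonds. Two things make the synthesis hard: each of the three biaryl bonds joins carbons flanked by two oxygens on both sides, the central one between a pentasubstituted and a hexasubstituted ring; and the chlorine must end up on C3 although B5 and the four CH positions of rings A and D are equally nucleophilic, so it cannot be introduced late. The strategy rests on the fact that B3 and C1 each sit between two oxygen-bearing carbons (B2/B4 and C2/C6) and that rings B and C each have the 1,3,5-oxygen pattern of a folded triacetate chain: B3, B4, B5, B6, B1, B2 map onto the CH2 group and positions 6, 5, 4, 3, 2 of a 4-methoxy-2-pyrone bearing ring A at its 3-position, and C1, C2, C3, C4, C5, C6 onto the same atoms of a second pyrone with chlorine at its 5-position and ring D at its 3-position. B3 and C1 can therefore begin as the two CH2 groups of an ethylene bridge between the 6-positions of two pyrones, and the hindered biaryl bond as an ordinary sp3–sp3 bond.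

## Retrosynthetic reasoning

**11 ⇒ 10.** The last disconnection is the eight O–CH3 bonds. Methyl ethers survive organolithium, palladium and hot alkoxide chemistry, and two of them (on B6 and C4) are present from the start as the 4-methoxy groups of the pyrones. The forward step is a global Lewis-acid ether cleavage that must leave the C–Cl bond and the biaryl bonds alone.

**10 ⇒ 8.** The B2–B3 and C1–C6 bonds are cut, and rings B and C are unfolded into two 4-methoxy-2-pyrones joined by an ethylene bridge. This cut is preferred to any cut of a biaryl bond for three reasons:
- it turns the most hindered bond of the target, B3–C1, into an sp3–sp3 bond;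
- it fixes the oxygen pattern of both rings (lactone carbonyl → B2–OH and C6–OH, ring oxygen → B4–OH and C2–OH, 4-methoxy → B6–OMe and C4–OMe);
- the chlorine of ring C becomes a substituent at the 5-position of one pyrone, where it can be placed without ambiguity.

Compounds 10 and 8 are isomers. Forward, base has to open both lactones to the diester 9, and each bridge carbon has to acylate itself with the ester of its own unit, after which tautomerisation gives the two arenes.

**8 ⇒ 6 + two molecules of 7.** The two bonds between the pyrone 3-positions and rings A and D (A1–B1 and D1–C5) are cut. Rings A and D are identical, so one twofold coupling serves both ends. These bonds are made late and by cross-coupling, not early by arylating a free 4-hydroxyl pyrone, because a 2,4,6-trimethoxyphenyl ring would take up any electrophilic chlorine or bromine meant for the pyrone ring or its methyl group. All halogens therefore have to be on the pyrones before the aryl rings arrive, and bromine at the 3-position beside chlorine at the 5-position gives the coupling its site selectivity.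

**6 ⇒ 2 + 4.** The CH2–CH2 bond is cut. The two halves differ (one carries chlorine), so an oxidative dimerisation is of no use; the bond is made by alkylating the lithium dienolate 5 of 2 with bromide 4. The chlorinated half is made the electrophile because both of its nucleophilic ring positions are blocked, which keeps the side-chain bromination clean.

**4 ⇒ 3 ⇒ 2 ⇒ 1.** Three carbon–halogen bonds are removed in the reverse of their order of introduction. The order follows the innate reactivity of pyrone 1, which is commercial. Electrophiles attack the 3-position first, so bromine (the coupling handle) goes there. The second electrophile, chlorine, can then only go to the 5-position. The radical bromination of the methyl group comes last, when no ring position is left to compete. Compound 2 serves twice, as the nucleophilic half and as the precursor of the electrophilic half.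

## Alternatives that were turned down

**Alternative 1:** The B3–C1 bond is cut and made last, inside a ring.
- Disconnection and key step: the two biaryl halves are first tied together through the oxygens on B4 and C2 as a methylene acetal, giving bromide A2 (bromine on C1, hydrogen on B3). Zerovalent palladium would insert into the C1–Br bond and the arylpalladium would arylate the neighbouring B3–H bond, closing a seven-membered dibenzo-1,3-dioxepine in A1. Cleaving the O–CH2–O bridge together with the ten methyl ethers would give the target.
- For it: intramolecular direct arylation through a temporary tether is an established reaction type, so this key step stands on firmer ground than an untried double ring transformation; on that point it is the stronger plan. The tether decides which positions join (B3 and B5 are equivalent in A2), and a chiral tether could even control the axis if that were wanted.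
- Against it:
  - A2 already contains the A–B and C–D biaryl bonds, each with four ortho oxygens, so two hindered couplings come before the key step.
  - Each half needs exactly one oxygen (on B4, on C2) set apart from its neighbours by protecting-group work.
  - Ring C must be assembled as a hexasubstituted arene carrying Br, Cl, ring D and differentiated oxygens in fixed order.
  - A mixed methylene acetal of two different hindered phenols must be made without the symmetrical acetals.
  - The palladium must attack a C–H flanked by two oxygens and form a fourfold ortho-substituted biaryl within a seven-membered ring.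
- Comparison: the step count should be well over twice that of the chosen route. The chosen route offers, in place of a precedented key step, a seven-step sequence in which no bond between two oxygen-flanked arene carbons is made by coupling and the chlorine position follows from the order of two halogenations.

**Alternative 2:** Ring B is disconnected into a four-carbon and a two-carbon piece.
- Disconnection and key step: the four-carbon piece is the racemic 3-ethoxy-4-arylcyclobutenone A4, whose aryl group is the complete ring C–D unit, on the sp3 carbon that becomes B3. The two-carbon piece is the silyl ynol ether A5 of ring A. On heating, A4 ring-opens, the alkyne of A5 adds across the C=C=O unit so formed (B1–B2 and B5–B6), the new four-membered ring opens again and a six-electron electrocyclisation restores the B2–B3 bond. Tautomerisation gives phenol A3 with three different oxygen groups on ring B (free OH at B2, ethyl ether at B4, silyl ether at B6).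
- For it: the benzannulation is a known pericyclic cascade with built-in regiochemistry. It creates the A–B and B–C bonds without cross-coupling, since both rings arrive as substituents, and it delivers ring B with every oxygen distinguished, which the chosen route cannot match (though it does not need it).
- Against it:
  - It builds only one of the four rings; the C–D unit, with its chlorine, its hexasubstituted ring C and its hindered biaryl bond, must be made conventionally beforehand.
  - That unit must then be attached, through a carbon flanked by two methoxy groups, to the sp3 carbon of a cyclobutenone.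
  - A4 is a vinylogous ester with a doubly activated acidic C–H and is prone to premature ring opening.
  - A5 is an electron-rich aryl ynol ether that needs a homologation of the corresponding ester and careful handling.
  - The electrocyclisation must bring a terminus bearing the very bulky aryl group into bonding distance, while the ortho methoxy groups of both partners crowd the cycloaddition.
  - Ethyl, silyl and methyl groups all have to come off at the end.
- Comparison: one ring is made per key step instead of two, the hardest ring (ring C) is not addressed by the key step at all, and the steps to A4 alone should outnumber the whole chosen sequence.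

**Alternative 3:** The outer rings are made by the same kind of polyketide folding that the chosen route uses for the inner ones.
- Disconnection and key step: the A1–A2 and D1–D2 bonds are cut, which turns rings A and D into two (E)-3-methoxy-5-oxohex-2-enoate chains attached through their terminal CH2 groups to B1 and C5 of a preformed, permethylated B–C biaryl, A7. An alkoxide base would deprotonate each benzylic CH2 next to its ketone, each enolate would attack its own ester in a six-membered closure, and enolisation would give A6, in which rings A and D each carry two free hydroxyls.
- For it: the nucleophilic carbons are benzylic and therefore more acidic than the bridge carbons of the chosen precursor. The chains are already open and the two closures are far apart, so there is no 1,4-diketone, no cross-aldol and no α-chloro ketone. On the chemistry of the key step this alternative is at least as good as the chosen one, probably better.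
- Against it:
  - It leaves the B3–C1 bond, the most hindered bond of the molecule, to a conventional cross-coupling or an unselective oxidative coupling, with ring C hexasubstituted and made unsymmetrical by its chlorine.
  - It needs that core with two benzylic handles at B1 and C5, each between two methoxy groups, onto which two six-carbon chains of defined double-bond geometry must be built.
- Comparison: reaching A7 should take roughly twice as many steps as the whole chosen route. The chosen strategy forms the central bond as an sp3–sp3 alkylation and reaches its precursor in five steps; it pays with a less certain key step.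

Key step: step 6

Assumption: the target is drawn without stereodescriptors, so the B3–C1 axis is left unassigned and the route delivers the racemate (or interconverting rotamers).

## Route

Step 1
Reactants: 1 4-methoxy-6-methyl-2H-pyran-2-one
Product: 2 3-bromo-4-methoxy-6-methyl-2H-pyran-2-one
Conditions: NBS, MeCN, 0 °C to rt, dark
Reagents that add atoms: N-bromosuccinimide, O=C1CCC(=O)N1Br
Why: Electrophilic bromination goes to the 3-position, the α-carbon of the vinylogous carbonate and the most nucleophilic ring carbon of this pyrone; ionic conditions in the dark leave the 6-methyl group alone.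

Step 2
Reactants: 2 3-bromo-4-methoxy-6-methyl-2H-pyran-2-one
Product: 3 3-bromo-5-chloro-4-methoxy-6-methyl-2H-pyran-2-one
Conditions: NCS, AcOH, 60 °C
Reagents that add atoms: N-chlorosuccinimide, O=C1CCC(=O)N1Cl
Why: Electrophilic chlorination; with the 3-position blocked, the 5-position (β-carbon of the ring enol ether) is the remaining nucleophilic ring carbon, by analogy with 3,5-dihalogenation in the 2-pyrone series. The chlorine is placed now because no trimethoxyphenyl ring is yet present to compete.

Step 3
Reactants: 3 3-bromo-5-chloro-4-methoxy-6-methyl-2H-pyran-2-one
Product: 4 3-bromo-6-(bromomethyl)-5-chloro-4-methoxy-2H-pyran-2-one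
Conditions: NBS, AIBN (cat.), PhCF3, reflux
Reagents that add atoms: N-bromosuccinimide, O=C1CCC(=O)N1Br
Why: Wohl–Ziegler bromination of the 6-methyl group, whose radical is allylic and conjugated with the pyrone; both nucleophilic ring carbons already carry halogen, so ionic ring bromination has no outlet, and one equivalent of NBS limits dibromination.

Step 4
Reactants: 2 3-bromo-4-methoxy-6-methyl-2H-pyran-2-one, 4 3-bromo-6-(bromomethyl)-5-chloro-4-methoxy-2H-pyran-2-one
Product: 6 3-bromo-6-[2-(3-bromo-4-methoxy-2-oxo-2H-pyran-6-yl)ethyl]-5-chloro-4-methoxy-2H-pyran-2-one, via lithium dienolate 5 (not isolated)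
Conditions: LiN(SiMe3)2, THF, −78 °C; then 4, DMPU, −78 to −40 °C
Reagents that add atoms: none
Why: The amide base removes a proton from the 6-methyl group (vinylogous α-position of the lactone) without touching the 3-bromine, and the extended enolate 5 alkylates at its exocyclic carbon by SN2 displacement on the primary, allylic-type bromide 4.

Step 5
Reactants: 6 3-bromo-6-[2-(3-bromo-4-methoxy-2-oxo-2H-pyran-6-yl)ethyl]-5-chloro-4-methoxy-2H-pyran-2-one, 7 (2,4,6-trimethoxyphenyl)boronic acid
Product: 8 5-chloro-4-methoxy-6-{2-[4-methoxy-2-oxo-3-(2,4,6-trimethoxyphenyl)-2H-pyran-6-yl]ethyl}-3-(2,4,6-trimethoxyphenyl)-2H-pyran-2-one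
Conditions: 7 (3 equiv), Pd(OAc)2 (cat.), SPhos (2-dicyclohexylphosphino-2',6'-dimethoxybiphenyl), K3PO4, toluene/H2O, 80 °C
Reagents that add atoms: none
Why: Twofold Suzuki–Miyaura coupling; the two C–Br bonds at the 3-positions (α to the lactone carbonyl) add to zerovalent palladium well before the C–Cl bond at the electron-rich, flanked 5-position. The dialkylbiarylphosphine allows transmetalation of the di-ortho-substituted boronic acid, and its excess offsets protodeboronation.

Step 6
Reactants: 8 5-chloro-4-methoxy-6-{2-[4-methoxy-2-oxo-3-(2,4,6-trimethoxyphenyl)-2H-pyran-6-yl]ethyl}-3-(2,4,6-trimethoxyphenyl)-2H-pyran-2-one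
Product: 10 3-chloro-4,4'-dimethoxy-3',5-bis(2,4,6-trimethoxyphenyl)-[1,1'-biphenyl]-2,2',6,6'-tetrol, via ring-opened diester 9 (not isolated)
Conditions: NaOMe (8 equiv), MeOH, reflux, Ar; then aq HCl
Reagents that add atoms: none
Why: Proposed new method: methoxide should add to each lactone carbonyl and open it to the ring-opened diester 9, which the excess base holds as its conjugated dienolates; the former ring leaves the ester and the ketone arm cis on the C=C bond, and in that form the chlorine stays on an sp2 carbon. A small equilibrium amount of the ketone enolate on the bridge side then attacks the ester of its own unit, methoxide leaves and the cyclohexadienone enolises to the arene, so the net change is an isomerisation. The closest known reaction type is the alkoxide-induced isomerisation of a 4-methoxy-6-methyl-2-pyrone to 5-methoxyresorcinol by lactone opening and Claisen closure; here it must occur twice, on neighbouring carbons, with a 3-aryl group beside each ester. Ring B closes by 6-(enolendo)-exo-trig attack forming B2–B3, and ring C in the same mode forming C1–C6. No stereocentre is set: the transient sp3 centres vanish on aromatisation and the B3–C1 axis forms without control. The step needs Claisen closure to win over re-lactonisation, over five-ring aldol condensation of the transient 1,4-diketone and over loss of chloride from the keto tautomer; lactonisation and aldol addition are reversible whereas aromatisation to the phenoxide is not, the excess base keeps the ketones masked as dienolates, and once the first ring has formed the 1,4-diketone no longer exists. Methoxide in methanol makes ester exchange and exchange of the 4-methoxy groups degenerate.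

Step 7
Reactants: 10 3-chloro-4,4'-dimethoxy-3',5-bis(2,4,6-trimethoxyphenyl)-[1,1'-biphenyl]-2,2',6,6'-tetrol
Product: 11 3-chloro-3',5-bis(2,4,6-trihydroxyphenyl)-[1,1'-biphenyl]-2,2',4,4',6,6'-hexol
Conditions: BBr3 (excess), CH2Cl2, −78 °C to rt; then degassed MeOH, H2O
Reagents that add atoms: none
Why: Lewis-acid ether cleavage: BBr3 coordinates each methoxy oxygen and bromide removes the methyl group by SN2, while the aryl chloride and the biaryl bonds are inert. Degassed work-up protects the oxidation-prone dodecaphenol.

## Compound list

1 | 4-methoxy-6-methyl-2H-pyran-2-one | COC1=CC(=O)OC(C)=C1 | starting material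
2 | 3-bromo-4-methoxy-6-methyl-2H-pyran-2-one | COC1=C(Br)C(=O)OC(C)=C1 | intermediate
3 | 3-bromo-5-chloro-4-methoxy-6-methyl-2H-pyran-2-one | COC1=C(Br)C(=O)OC(C)=C1Cl | intermediate
4 | 3-bromo-6-(bromomethyl)-5-chloro-4-methoxy-2H-pyran-2-one | COC1=C(Br)C(=O)OC(CBr)=C1Cl | intermediate
5 | [(3-bromo-4-methoxy-2-oxo-2H-pyran-6-yl)methyl]lithium (lithium dienolate of 2, not isolated) | [Li]CC1=CC(OC)=C(Br)C(=O)O1 | intermediate
6 | 3-bromo-6-[2-(3-bromo-4-methoxy-2-oxo-2H-pyran-6-yl)ethyl]-5-chloro-4-methoxy-2H-pyran-2-one | COC1=C(Br)C(=O)OC(CCC2=C(Cl)C(OC)=C(Br)C(=O)O2)=C1 | intermediate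
7 | (2,4,6-trimethoxyphenyl)boronic acid | COc1cc(OC)c(B(O)O)c(OC)c1 | starting material
8 | 5-chloro-4-methoxy-6-{2-[4-methoxy-2-oxo-3-(2,4,6-trimethoxyphenyl)-2H-pyran-6-yl]ethyl}-3-(2,4,6-trimethoxyphenyl)-2H-pyran-2-one | COc1cc(OC)c(C2=C(OC)C=C(CCC3=C(Cl)C(OC)=C(c4c(OC)cc(OC)cc4OC)C(=O)O3)OC2=O)c(OC)c1 | intermediate
9 | dimethyl (2E,10E)-4-chloro-3,10-dimethoxy-5,8-dioxo-2,11-bis(2,4,6-trimethoxyphenyl)dodeca-2,10-dienedioate (CHCl centre unassigned, lost on aromatisation; not isolated) | COC(=O)/C(c1c(OC)cc(OC)cc1OC)=C(/OC)CC(=O)CCC(=O)C(Cl)/C(OC)=C(/c1c(OC)cc(OC)cc1OC)C(=O)OC | intermediate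
10 | 3-chloro-4,4'-dimethoxy-3',5-bis(2,4,6-trimethoxyphenyl)-[1,1'-biphenyl]-2,2',6,6'-tetrol (OH on B2, B4, C2, C6; OMe on B6, C4 and on rings A and D) | COc1cc(OC)c(-c2c(OC)cc(O)c(-c3c(O)c(Cl)c(OC)c(-c4c(OC)cc(OC)cc4OC)c3O)c2O)c(OC)c1 | intermediate
11 | 3-chloro-3',5-bis(2,4,6-trihydroxyphenyl)-[1,1'-biphenyl]-2,2',4,4',6,6'-hexol (CNP0271703.0) | Oc1cc(O)c(-c2c(O)cc(O)c(-c3c(O)c(Cl)c(O)c(-c4c(O)cc(O)cc4O)c3O)c2O)c(O)c1 | target

## Step count and least certain steps

Total step count: 7. Longest linear sequence: 7 steps (1 → 2 → 3 → 4 → 6 → 8 → 10 → 11); compound 2 re-enters at step 4 and boronic acid 7 enters at step 5.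

**Step 6 (key step, the one step beyond known chemistry).**
- What may go wrong: the reaction stalls at ring-opened material that re-lactonises on acidification, because C-acylation by a weakly populated enolate on a hindered, vinylogous ester is slow. Forcing conditions then open the way to cyclopentenone formation by aldol condensation of the 1,4-diketone and to Favorskii-type or solvolytic loss of chloride from the keto tautomer of the chlorinated unit. Closure of only one ring is a further possible outcome.
- Fallback (known chemistry, gives up the ring transformation): all three aryl–aryl bonds are made by Suzuki–Miyaura coupling of 2,6-dimethoxyaryl partners. It sets out from boronic acid 7 and comes back to the route at target 11. Commercial 2-chloro-1,3,5-trimethoxybenzene is brominated twice (NBS, MeCN) to 1,3-dibromo-5-chloro-2,4,6-trimethoxybenzene F1. Twofold coupling of F1 with 7 (Pd(OAc)2, SPhos, K3PO4, toluene/H2O, 100 °C) gives 5'-chloro-2,2',2'',4,4',4'',6,6',6''-nonamethoxy-1,1':3',1''-terphenyl F2, whose two outer rings are equivalent. One equivalent of NBS brominates one of its four equivalent free positions to give the 3-bromo terphenyl F3. Coupling of F3 with 7 under the same conditions gives 3-chloro-2,2',4,4',6,6'-hexamethoxy-3',5-bis(2,4,6-trimethoxyphenyl)-1,1'-biphenyl F4, the dodecamethyl ether of the target. BBr3 as in step 7 then gives 11.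

**Step 4.**
- What may go wrong: proton transfer from the acidic CH2Br group of 4 to the lithium dienolate 5, followed by self-condensation of the electrophile; attack of 5 on ring carbons of 4 instead of SN2 substitution; a second alkylation of the product at its bridge.
- Fallback (olefination and reduction in place of alkylation): it sets out from 2 and 4 and comes back at 6. Oxidation of the methyl group of 2 (SeO2, dioxane, heat) gives 3-bromo-4-methoxy-2-oxo-2H-pyran-6-carbaldehyde F5. Bromide 4 and PPh3 give [(3-bromo-5-chloro-4-methoxy-2-oxo-2H-pyran-6-yl)methyl]triphenylphosphonium bromide F6. Wittig reaction of the ylide of F6 (K2CO3, CH2Cl2) with F5 gives 3-bromo-6-[(E)-2-(3-bromo-4-methoxy-2-oxo-2H-pyran-6-yl)ethenyl]-5-chloro-4-methoxy-2H-pyran-2-one F7. Diimide (2-nitrobenzenesulfonyl hydrazide, Et3N) saturates only the disubstituted bridge double bond, leaving the halogens and ring double bonds, and gives 6.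

**Step 5.**
- What may go wrong: protodeboronation of 7 outruns the slow, hindered transmetalation, so the second coupling stays incomplete; the 5-chlorine is drawn into coupling once the bromides are consumed; hot aqueous base opens a lactone or displaces a 4-methoxy group.
- Fallback (arylation split over two stages so that each hindered coupling is a single event): it sets out from 2, 4 and 7 and comes back at 8. Coupling of 2 with 7 under the step 5 conditions gives 4-methoxy-6-methyl-3-(2,4,6-trimethoxyphenyl)-2H-pyran-2-one F8. Its lithium dienolate (LiN(SiMe3)2, THF, −78 °C) is alkylated with 4 to give 3-bromo-5-chloro-4-methoxy-6-{2-[4-methoxy-2-oxo-3-(2,4,6-trimethoxyphenyl)-2H-pyran-6-yl]ethyl}-2H-pyran-2-one F9. One further coupling of F9 with 7 gives 8.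

**Step 2.**
- What may go wrong: substitution at the 5-position of the electron-poorer bromopyrone is sluggish, and under forcing conditions ipso attack at the 3-position exchanges bromine for chlorine, scrambling the two halogens on which the later site selectivity depends.
- Fallback (one kind of halogen, site selectivity by position instead of by halogen): it sets out from 1 and comes back at 8. Exhaustive chlorination of 1 (SO2Cl2, CH2Cl2) gives 3,5-dichloro-4-methoxy-6-methyl-2H-pyran-2-one F10. Radical bromination as in step 3 gives 6-(bromomethyl)-3,5-dichloro-4-methoxy-2H-pyran-2-one F11. Alkylation of lithium dienolate 5 with F11 as in step 4 gives 3-bromo-6-[2-(3,5-dichloro-4-methoxy-2-oxo-2H-pyran-6-yl)ethyl]-4-methoxy-2H-pyran-2-one F12. Twofold coupling of F12 with 7 (Pd(OAc)2, SPhos, K3PO4) at the C–Br bond and at the C–Cl bond α to the lactone carbonyl, the more reactive of the two chlorides, gives 8.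

## Further compounds

F1 | step 6 | 1,3-dibromo-5-chloro-2,4,6-trimethoxybenzene | COc1c(Br)c(OC)c(Cl)c(OC)c1Br
F2 | step 6 | 5'-chloro-2,2',2'',4,4',4'',6,6',6''-nonamethoxy-1,1':3',1''-terphenyl | COc1cc(OC)c(-c2c(OC)c(Cl)c(OC)c(-c3c(OC)cc(OC)cc3OC)c2OC)c(OC)c1
F3 | step 6 | 3-bromo-5'-chloro-2,2',2'',4,4',4'',6,6',6''-nonamethoxy-1,1':3',1''-terphenyl | COc1cc(OC)c(-c2c(OC)c(Cl)c(OC)c(-c3c(OC)cc(OC)c(Br)c3OC)c2OC)c(OC)c1
F4 | step 6 | 3-chloro-2,2',4,4',6,6'-hexamethoxy-3',5-bis(2,4,6-trimethoxyphenyl)-1,1'-biphenyl | COc1cc(OC)c(-c2c(OC)cc(OC)c(-c3c(OC)c(Cl)c(OC)c(-c4c(OC)cc(OC)cc4OC)c3OC)c2OC)c(OC)c1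
F5 | step 4 | 3-bromo-4-methoxy-2-oxo-2H-pyran-6-carbaldehyde | COC1=C(Br)C(=O)OC(C=O)=C1
F6 | step 4 | [(3-bromo-5-chloro-4-methoxy-2-oxo-2H-pyran-6-yl)methyl]triphenylphosphonium bromide | COC1=C(Br)C(=O)OC(C[P+](c2ccccc2)(c2ccccc2)c2ccccc2)=C1Cl.[Br-]
F7 | step 4 | 3-bromo-6-[(E)-2-(3-bromo-4-methoxy-2-oxo-2H-pyran-6-yl)ethenyl]-5-chloro-4-methoxy-2H-pyran-2-one | COC1=C(Br)C(=O)OC(/C=C/C2=C(Cl)C(OC)=C(Br)C(=O)O2)=C1
F8 | step 5 | 4-methoxy-6-methyl-3-(2,4,6-trimethoxyphenyl)-2H-pyran-2-one | COc1cc(OC)c(C2=C(OC)C=C(C)OC2=O)c(OC)c1
F9 | step 5 | 3-bromo-5-chloro-4-methoxy-6-{2-[4-methoxy-2-oxo-3-(2,4,6-trimethoxyphenyl)-2H-pyran-6-yl]ethyl}-2H-pyran-2-one | COc1cc(OC)c(C2=C(OC)C=C(CCC3=C(Cl)C(OC)=C(Br)C(=O)O3)OC2=O)c(OC)c1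
F10 | step 2 | 3,5-dichloro-4-methoxy-6-methyl-2H-pyran-2-one | COC1=C(Cl)C(=O)OC(C)=C1Cl
F11 | step 2 | 6-(bromomethyl)-3,5-dichloro-4-methoxy-2H-pyran-2-one | COC1=C(Cl)C(=O)OC(CBr)=C1Cl
F12 | step 2 | 3-bromo-6-[2-(3,5-dichloro-4-methoxy-2-oxo-2H-pyran-6-yl)ethyl]-4-methoxy-2H-pyran-2-one | COC1=C(Br)C(=O)OC(CCC2=C(Cl)C(OC)=C(Cl)C(=O)O2)=C1
A1 | alternative 1 | methylene-bridged quaterphenyl decamethyl ether (dibenzo-1,3-dioxepine across B4–O and C2–O) | COc1cc(OC)c(-c2c(OC)c3c(cc2OC)OCOc2c(Cl)c(OC)c(-c4c(OC)cc(OC)cc4OC)c(OC)c2-3)c(OC)c1
A2 | alternative 1 | open methylene acetal linking B4–O and C2–O, bromine on C1, hydrogen on B3 | COc1cc(OC)c(-c2c(OC)cc(OCOc3c(Br)c(OC)c(-c4c(OC)cc(OC)cc4OC)c(OC)c3Cl)cc2OC)c(OC)c1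
A3 | alternative 2 | quaterphenyl with ring B as free B2–OH, ethyl ether on B4 and triisopropylsilyl ether on B6 | CCOc1cc(O[Si](C(C)C)(C(C)C)C(C)C)c(-c2c(OC)cc(OC)cc2OC)c(O)c1-c1c(OC)c(Cl)c(OC)c(-c2c(OC)cc(OC)cc2OC)c1OC
A4 | alternative 2 | racemic 3-ethoxy-4-aryl-cyclobut-2-en-1-one carrying the ring C–D unit on the sp3 carbon | CCOC1=CC(=O)C1c1c(OC)c(Cl)c(OC)c(-c2c(OC)cc(OC)cc2OC)c1OC
A5 | alternative 2 | triisopropyl{[(2,4,6-trimethoxyphenyl)ethynyl]oxy}silane | COc1cc(OC)c(C#CO[Si](C(C)C)(C(C)C)C(C)C)c(OC)c1
A6 | alternative 3 | target as its octamethyl ether with rings A and D each carrying two free OH | COc1cc(O)c(-c2c(OC)cc(OC)c(-c3c(OC)c(Cl)c(OC)c(-c4c(O)cc(OC)cc4O)c3OC)c2OC)c(O)c1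
A7 | alternative 3 | dimethyl (2E,2'E)-6,6'-(3-chloro-2,2',4,4',6,6'-hexamethoxy-[1,1'-biphenyl]-3',5-diyl)bis(3-methoxy-5-oxohex-2-enoate) | COC(=O)/C=C(\CC(=O)Cc1c(OC)cc(OC)c(-c2c(OC)c(Cl)c(OC)c(CC(=O)C/C(OC)=C\C(=O)OC)c2OC)c1OC)OC
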